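Take one lifetime of J as the unit of time: the stay in which J falls by a factor e. Two chemists dispute whether that unit matters here.

| flask | Q | D | remark | time |
|---|---|---|---|---|
| dusk | 0.20 M | 20 µM | run made earlier |  |
| midnight | 0.20 M | 13 µM | run made earlier |  |
| spring | 0.20 M | 30 µM | run made earlier |  |
| violet | 0.20 M (fed, over 2.40 d) | 20 µM | a stirred flask in which Q is dosed at a steady rate over 2.40 d without added volume, worked up at 3.0 d | 3.0 d |
| amber | 0.20 M | 20 µM | a closed flask charged with all of it at once and left for 3.0 d | 3.0 d |
| ochre | 0.20 M | 20 µM | one stirred flow tank at steady state, fed with the mixture as stated, mean residence time 30.0 d |  |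
| blue | 0.20 M | 20 µM | one stirred flow tank at steady state, fed with the mixture as stated, mean residence time 3.0 d |  |

dusk run (percent of the Q charged)

| time / h | J / % |
|---|---|
| 8.00 | 97.1 |
| 15.0 | 94.1 |
| 20.0 | 91.9 |
| 30.0 | 88.7 |
| 40.0 | 84.1 |

midnight run (percent of the Q charged)

| time / d | J / % |
|---|---|
| 0.250 | 98.5 |
| 0.625 | 97.3 |
| 1.25 | 92.7 |
| 2.08 | 87.3 |
| 3.00 | 82.1 |
| 4.00 | 76.4 |

spring run (percent of the Q charged)

| time / d | J / % |
|---|---|
| 0.625 | 91.2 |
| 1.25 | 82.4 |
| 1.67 | 77.1 |
| 2.50 | 68.3 |
| 3.00 | 63.1 |
| 4.00 | 54.6 |

(each reading ± 0.5 percentage points)

- the stated concentrations are those of everything mixed, before any reaction; amounts are the same in each set-up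
- the numbers in the tables scatter by 0.5 percentage points (one standard deviation)
- the feed brings no volume worth counting
- the earlier runs were made in a closed, stirred flask

1. the set-up with the highest amount of J at the outlet or at the end, in percent of the Q put in ("none" if the first two lie within 2 percentage points) (violet / amber / ochre / blue / none)
2. amount of J at the outlet or at the end, in percent of the Q put in, violet
3. amount of J at the outlet or at the end, in percent of the Q put in, amber
4. amount of J at the outlet or at the end, in percent of the Q put in, ochre
5. amount of J at the outlet or at the end, in percent of the Q put in, blue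

The first chemist holds that “Q gives J essentially at once, with no visible lag, and J is then slowly lost”. The second chemist holds to one step, first order in Q and in D, with all reacted Q read as J. That chemist points to the first midnight reading, 98.5% at 0.250 d. On that view a longer stay costs no J.

My own reckoning starts from the readings. The spring run falls from 91.2% to 54.6% between 0.625 d and 4.00 d, which is a constant of 0.152 /d. The midnight run reads 0.0678 /d. These constants stand in a ratio of 2.24, and the amounts of D in a ratio of 2.31. So the loss looks pseudo-first-order in J, with its constant following D. At the charged D that reading gives 0.101 /d.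

The turnover count is this constant times the time J spends in the flask. Amber and blue have 0.304, and ochre has 3.04, a much larger count. A closed flask keeps e to the minus count, and a tank keeps one over one plus the count. Violet's J is on average younger, with a mean stay of 1.80 d. That gives a count of 0.182, the lowest of the set, and my rough survival of 83.4%.

The forecast, which is the first chemist's, averages over the dosing instead. It names violet with 83.6%, and gives amber 73.8%, ochre 24.8% and blue 76.7%.

The simulation gives violet as best: violet 83.3%, amber 73.6%, ochre 24.2%, blue 75.4%.

    Q + D → J + D, rate k1*[Q]^1.5*[D]/(1 + ([Q]/Kh1)^1.5) (18.7 mM, k = 458 /M^1.5/s)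
    D + J → D + E (k = 0.0603 /M/s)

The second chemist's fit gives ochre 99.9%, against the simulated 24.2%. Ochre's count of 3.04 gives 24.8% by the tank rule, and 75.6% of the Q charged stands as E at ochre's outlet. The second chemist's view has its region at small counts: at the first midnight reading the count is 0.0165, and J reads 98.5%. Violet has not come to rest at 3.0 d. Held to 30.0 d, its count reaches 2.92, which leaves 5.39% by the closed-flask rule. The simulated amount of J there is 5.00%.

(The data were computed on assumed constants, and the scatter is random.)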